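The disconnection cuts the quinone ring (C1′–C4′, C4a′, C8a′ of the naphthoquinone) back to a four-membered ring. C1′–C4′ are the four carbons of a squarate. C8a′ and C4a′ are the ipso and ortho carbons of protected 4-bromo-2-methylphenol. Heating the 4-aryl-4-hydroxy-3-isopropoxycyclobutenone opens it to a vinylketene that closes onto the arene. One operation therefore delivers the naphthoquinone with the heteroatom at C2′, hydrogen at C3′ and the 6′-oxy-7′-methyl pattern. Ammonia then exchanges the C2′ alkoxy group. The C1–C17 chain grows from a methylboronate by nine Matteson homologations under one chiral diol (C12 to C4). A metathesis-made lactone locks the C2=C3 Z geometry and masks the acid.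

Key step: step 4

Remarks
- Numbering: chain atoms run from C1 (carboxyl) to C17 (amide carbonyl). The hydroxymethyl carbon on C4 is C18. Naphthoquinone atoms carry primes, and C2′ bears nitrogen.
- Abbreviations: PMB = 4-methoxybenzyl, TBS = tert-butyldimethylsilyl, DICHED = 1,2-dicyclohexylethane-1,2-diol.
- "Syn" and "anti" refer to the zigzag drawing of the main chain, with boron standing for the next chain atom.
- Assumption: boronates of (R,R)-DICHED give (αS)-α-chloroboronates with LiCHCl2/ZnCl2, and chloride is always displaced with inversion.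
- Compounds 4 and 7 are racemic; their stereocentre disappears later.

Step 1
Reactants: 1 4-bromo-2-methylphenol
Product: 2 (4-bromo-2-methylphenoxy)(tert-butyl)dimethylsilane
Conditions: TBSCl, imidazole, DMF, rt
Reagents that add atoms: tert-butyldimethylsilyl chloride, CC(C)(C)[Si](C)(C)Cl
Why: Imidazole-promoted silylation of a phenol; the silyl ether tolerates bromine–lithium exchange and heat and falls off with hydroxide in step 23.

Step 2
Reactants: 3 diisopropyl squarate
Product: 5 3-isopropoxycyclobut-3-ene-1,2-dione, via hydroxycyclobutenone 4 (not isolated)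
Conditions: LiAlH(OtBu)3, THF, −78 to −20 °C; 2 M HCl; then conc. HCl (cat.), CH2Cl2, rt
Reagents that add atoms: none
Why: The bulky hydride adds once in 1,2-fashion to a squarate carbonyl, and acid then causes the allylic transposition of the 4-hydroxycyclobutenone with loss of isopropanol, which leaves hydrogen on the carbon that becomes C3′.

Step 3
Reactants: 2 (4-bromo-2-methylphenoxy)(tert-butyl)dimethylsilane; 5 3-isopropoxycyclobut-3-ene-1,2-dione
Product: 7 4-[4-(tert-butyldimethylsilyloxy)-3-methylphenyl]-4-hydroxy-3-isopropoxycyclobut-2-en-1-one (racemic), via aryllithium 6 (not isolated)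
Conditions: n-BuLi, THF, −78 °C; then 5, −78 °C; aq NH4Cl
Reagents that add atoms: none
Why: Bromine–lithium exchange and 1,2-addition of the aryllithium, which attacks the ketone-like carbonyl next to the alkoxy-bearing carbon because the other carbonyl is a vinylogous ester; the new carbinol centre is racemic and is lost in step 4.

Step 4
Reactants: 7 4-aryl-4-hydroxy-3-isopropoxycyclobutenone
Product: 10 6-(tert-butyldimethylsilyloxy)-2-isopropoxy-7-methyl-1,4-naphthoquinone, via vinylketene 8 (not isolated), via hydroquinone 9 (not isolated)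
Conditions: p-xylene (0.02 M), 138 °C, Ar; then Ag2O, rt
Reagents that add atoms: none
Why: Heating opens the cyclobutenone by a conrotatory 4π electrocyclic reaction in which the hydroxyl group rotates outward, so that the aryl group stands cis to the ketene in 8. The ketene carbon (future C4′) then bonds to the free ortho carbon C4a′ in a thermally allowed disrotatory 6π electrocyclic closure of a six-membered ring, and tautomerisation gives hydroquinone 9, so the four-membered ring has grown by the two arene carbons C8a′ and C4a′. This is the Moore rearrangement of 4-aryl-4-hydroxycyclobutenones, and Ag2O then takes 9 to the quinone. No stereocentre is formed and the racemic carbinol centre of 7 disappears. The step needs closure at C4a′ (para to the methyl-bearing carbon) and not at C8′ (flanked by the methyl group), and the bulk of the methyl group buttressed by the silyloxy group should secure this. The place of the isopropoxy group next to C1′ was fixed in step 3 and is not at risk here.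

Step 5
Reactants: 10 2-isopropoxyquinone
Product: 11 2-amino-6-(tert-butyldimethylsilyloxy)-7-methyl-1,4-naphthoquinone
Conditions: NH3 (0.4 M in THF), 0 °C to rt
Reagents that add atoms: ammonia, N
Why: Addition–elimination of ammonia at C2′ of a 2-alkoxy-1,4-naphthoquinone (aminolysis of a vinylogous ester) replaces isopropoxide by the amino group, and the aprotic medium should spare the aryl silyl ether.

Step 6
Reactants: 12 methylboronic acid; 13 (1R,2R)-1,2-dicyclohexylethane-1,2-diol [(R,R)-DICHED]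
Product: 14 (4R,5R)-4,5-dicyclohexyl-2-methyl-1,3,2-dioxaborolane
Conditions: MgSO4, Et2O, rt
Reagents that add atoms: none
Why: Esterification of a boronic acid with a 1,2-diol, driven by the drying agent, installs the twofold-symmetric director that controls all nine chain stereocentres; its methyl group is the C12 methyl.

Step 7
Reactants: 14 methylboronate
Product: 16 C12–C14 boronate (4R,5R)-2-[(2R)-but-3-en-2-yl]-4,5-dicyclohexyl-1,3,2-dioxaborolane, via α-chloroboronate 15 (not isolated)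
Conditions: CH2Cl2, n-BuLi, THF, −100 °C; 14; ZnCl2, −100 °C to rt; crude 15, CH2=CHMgBr, THF, 0 °C to rt
Reagents that add atoms: dichloromethane, ClCCl; vinylmagnesium bromide, C=C[Mg]Br
Why: Matteson homologation, in which the ZnCl2-assisted 1,2-shift in the LiCHCl2 borate gives the (αS)-chloride under control of the diol and vinyl then displaces chloride with inversion; C12 is set as R because methyl comes from boron and C13 from the nucleophile.

Step 8
Reactants: 16 C12–C14 boronate
Product: 18 C11–C14 boronate (B and OPMB on C11; OPMB syn to the C12 methyl), via α-chloroboronate 17 (not isolated)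
Conditions: CH2Cl2, n-BuLi, THF, −100 °C; 16; ZnCl2, to rt; crude 17, 4-methoxybenzyl alcohol, NaH, THF/DMSO, rt
Reagents that add atoms: dichloromethane, ClCCl; 4-methoxybenzyl alcohol, OCc1ccc(OC)cc1
Why: Matteson homologation, in which the secondary allylic carbon C12 migrates with retention, the diol fixes the (αS)-chloride and the alkoxide displaces chloride with inversion through its borate, which sets C11.

Step 9
Reactants: 18 C11–C14 boronate
Product: 20 C10–C14 boronate (B and CH3 on C10; CH3 anti to C11-OPMB), via α-chloroboronate 19 (not isolated)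
Conditions: CH2Cl2, n-BuLi, THF, −100 °C; 18; ZnCl2 (excess), to rt; crude 19, MeMgBr, THF, 0 °C to rt
Reagents that add atoms: dichloromethane, ClCCl; methylmagnesium bromide, C[Mg]Br
Why: Matteson homologation under the same director followed by invertive transfer of methyl from the borate sets C10 in the same sense as C11, which in the zigzag means anti.

Step 10
Reactants: 20 C10–C14 boronate
Product: 22 C9–C14 boronate (B and OPMB on C9; anti to the C10 methyl and syn to C11-OPMB), via α-chloroboronate 21 (not isolated)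
Conditions: CH2Cl2, n-BuLi, THF, −100 °C; 20; ZnCl2, to rt; crude 21, 4-methoxybenzyl alcohol, NaH, THF/DMSO, rt
Reagents that add atoms: dichloromethane, ClCCl; 4-methoxybenzyl alcohol, OCc1ccc(OC)cc1
Why: Matteson homologation with alkoxide displacement; the diol again gives the (αS)-chloride and inversion sets C9.

Step 11
Reactants: 22 C9–C14 boronate
Product: 24 C8–C14 boronate (B and CH3 on C8; anti to C9-OPMB), via α-chloroboronate 23 (not isolated)
Conditions: CH2Cl2, n-BuLi, THF, −100 °C; 22; ZnCl2 (excess), to rt; crude 23, MeMgBr, THF, 0 °C to rt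
Reagents that add atoms: dichloromethane, ClCCl; methylmagnesium bromide, C[Mg]Br
Why: Matteson homologation with invertive methyl transfer sets C8 under control of the diol, independent of the stereocentres already in the chain.

Step 12
Reactants: 24 C8–C14 boronate
Product: 26 C7–C14 boronate (B and OPMB on C7; anti to the C8 methyl), via α-chloroboronate 25 (not isolated)
Conditions: CH2Cl2, n-BuLi, THF, −100 °C; 24; ZnCl2 (excess), to rt; crude 25, 4-methoxybenzyl alcohol, NaH, THF/DMSO, rt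
Reagents that add atoms: dichloromethane, ClCCl; 4-methoxybenzyl alcohol, OCc1ccc(OC)cc1
Why: Matteson homologation with alkoxide displacement sets C7 by the same diol-controlled chloride formation and inversion.

Step 13
Reactants: 26 C7–C14 boronate
Product: 28 C6–C14 boronate (B and CH3 on C6; anti to C7-OPMB), via α-chloroboronate 27 (not isolated)
Conditions: CH2Cl2, n-BuLi, THF, −100 °C; 26; ZnCl2 (excess), to rt; crude 27, MeMgBr, THF, 0 °C to rt
Reagents that add atoms: dichloromethane, ClCCl; methylmagnesium bromide, C[Mg]Br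
Why: Matteson homologation with invertive methyl transfer sets C6; extra ZnCl2 makes up for binding to the three ether oxygens.

Step 14
Reactants: 28 C6–C14 boronate
Product: 30 C5–C14 boronate (B and OPMB on C5; anti to the C6 methyl), via α-chloroboronate 29 (not isolated)
Conditions: CH2Cl2, n-BuLi, THF, −100 °C; 28; ZnCl2 (excess), to rt; crude 29, 4-methoxybenzyl alcohol, NaH, THF/DMSO, rt
Reagents that add atoms: dichloromethane, ClCCl; 4-methoxybenzyl alcohol, OCc1ccc(OC)cc1
Why: Matteson homologation with alkoxide displacement sets C5 and completes the all-anti C5–C11 array that a single director produces by itself.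

Step 15
Reactants: 30 C5–C14 boronate
Product: 32 C3–C14 allylboronate (B and the C3 vinyl group on C4; B syn to C5-OPMB), via α-chloroboronate 31 (not isolated)
Conditions: CH2Cl2, n-BuLi, THF, −100 °C; 30; ZnCl2 (excess), to rt; crude 31, CH2=CHMgBr, THF, 0 °C to rt
Reagents that add atoms: dichloromethane, ClCCl; vinylmagnesium bromide, C=C[Mg]Br
Why: Matteson homologation in which the chain carbon C3 is delivered as the nucleophile and boron is kept for C18, so that the same director sets C4 in the sense opposite to C5–C11, as the target requires.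

Step 16
Reactants: 32 C3–C14 allylboronate
Product: 34 dienol (4R,5R,6R,7R,8S,9S,10S,11S,12R by target numbering): C3 and C13 vinyl groups with four OPMB groups and the free C18 hydroxyl, via homologated boronate 33 (not isolated)
Conditions: BrCH2Cl, n-BuLi, THF, −78 °C to rt; then NaOH, H2O2, 0 °C
Reagents that add atoms: bromochloromethane, ClCBr; hydrogen peroxide, OO
Why: Methylene insertion with LiCH2Cl (Matteson-type 1,2-shift of C4 with retention) and oxidation of the primary boronate give the C18 alcohol and release the diol; no stereocentre is touched.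

Step 17
Reactants: 34 dienol
Product: 35 methacrylate of 34
Conditions: methacryloyl chloride, Et3N, DMAP (cat.), CH2Cl2, 0 °C
Reagents that add atoms: methacryloyl chloride, C=C(C)C(=O)Cl
Why: DMAP-catalysed acylation of the only free (primary) alcohol brings in C1, C2 and the C2 methyl group.

Step 18
Reactants: 35 methacrylate
Product: 37 lactone enal (3-methyl-5,6-dihydropyran-2-one on C4; E-enal C13=C14–C15HO), via vinyl lactone 36 (not isolated)
Conditions: second-generation Hoveyda–Grubbs catalyst RuCl2(H2IMes)(=CH-C6H4-2-OiPr) (10 mol %), toluene (2 mM), 80 °C; concentrate; (E)-crotonaldehyde (10 equiv), more catalyst, CH2Cl2, 40 °C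
Reagents that add atoms: (E)-crotonaldehyde, C/C=C/C=O
Why: Ring-closing metathesis of the methacrylate with the nearby C3 vinyl group closes the six-membered lactone, in which C2=C3 can only be Z, and cross metathesis of the remaining monosubstituted C13 alkene with crotonaldehyde should then give the E-enal under thermodynamic control.

Step 19
Reactants: 37 lactone enal
Product: 38 ethyl (15Z,13E)-dienoate lactone
Conditions: ethyl 2-[bis(2,2,2-trifluoroethoxy)phosphoryl]propanoate, KN(SiMe3)2, 18-crown-6, THF, −78 °C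
Reagents that add atoms: ethyl 2-[bis(2,2,2-trifluoroethoxy)phosphoryl]propanoate, CCOC(=O)C(C)P(=O)(OCC(F)(F)F)OCC(F)(F)F
Why: Still–Gennari olefination, in which the trifluoroethyl phosphonate with a dissociated potassium ion eliminates under kinetic control and should give the Z-trisubstituted C15=C16 alkene while the preformed anion leaves the lactone alone.

Step 20
Reactants: 38 ethyl dienoate lactone
Product: 40 lactone C17 carboxylic acid, via hydroxy diacid 39 (not isolated)
Conditions: LiOH, THF/MeOH/H2O, rt to 40 °C; 1 M HCl to pH 3, 0 °C; then PPTS (cat.), CH2Cl2, rt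
Reagents that add atoms: lithium hydroxide, [Li+].[OH-]
Why: Saponification cleaves the ethyl ester and opens the lactone, and on acidification only the Z-δ-hydroxy acid can close again (acid-catalysed lactonisation), which leaves C17 as the single free carboxyl group.

Step 21
Reactants: 40 lactone C17 carboxylic acid; 11 2-aminonaphthoquinone
Product: 43 protected amide (C17–N bond; four OPMB groups; lactone; aryl OTBS), via acid chloride 41 (not isolated), via sodium salt 42 (not isolated)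
Conditions: 40, 1-chloro-N,N,2-trimethylprop-1-en-1-amine, CH2Cl2, 0 °C; 11 (excess), NaH, THF, 0 °C; combine, −20 °C to rt
Reagents that add atoms: none
Why: N-acylation of a metallated 2-amino-1,4-naphthoquinone with an acid chloride made under neutral conditions from the α-chloroenamine; deprotonation makes up for the low nucleophilicity of the vinylogous amide nitrogen, and the neutral activation should keep the C15=C16 Z geometry.

Step 22
Reactants: 43 protected amide
Product: 44 tetraol lactone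
Conditions: DDQ, CH2Cl2/pH 7 phosphate buffer (10:1), 0 °C to rt
Reagents that add atoms: none
Why: Oxidative cleavage of the four 4-methoxybenzyl ethers by DDQ (hydride abstraction and hydrolysis of the oxocarbenium ion) leaves the electron-poor quinone, dienamide and lactone alone, and any acyl shift from the C18 to the C5 oxygen is harmless because step 23 opens either lactone.

Step 23
Reactants: 44 tetraol lactone
Product: 45 target CNP0594257.1, (2Z,4R,5R,6R,7R,8S,9S,10S,11S,12R,13E,15Z)-5,7,9,11-tetrahydroxy-4-(hydroxymethyl)-17-[(6-hydroxy-7-methyl-1,4-dioxonaphthalen-2-yl)amino]-2,6,8,10,12,16-hexamethyl-17-oxoheptadeca-2,13,15-trienoic acid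
Conditions: LiOH, THF/H2O (3:1), 0 °C; then 0.1 M HCl to pH 4–5, 0 °C
Reagents that add atoms: lithium hydroxide, [Li+].[OH-]
Why: Saponification opens the δ-lactone and hydroxide removes the electron-poor aryl silyl ether in the same operation while the amide is shielded as its N-anion, and cold acidification only to pH 4–5 should free the acid without renewed lactonisation.

Compound list
1 | 4-bromo-2-methylphenol | Cc1cc(Br)ccc1O | starting material
2 | (4-bromo-2-methylphenoxy)(tert-butyl)dimethylsilane | Cc1cc(Br)ccc1O[Si](C)(C)C(C)(C)C | intermediate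
3 | diisopropyl squarate | CC(C)OC1=C(OC(C)C)C(=O)C1=O | starting material
4 | 4-hydroxy-2,3-diisopropoxycyclobut-2-en-1-one (racemic) | CC(C)OC1=C(OC(C)C)C(=O)C1O | intermediate
5 | 3-isopropoxycyclobut-3-ene-1,2-dione | CC(C)OC1=CC(=O)C1=O | intermediate
6 | 4-(tert-butyldimethylsilyloxy)-3-methylphenyllithium | [Li]c1ccc(O[Si](C)(C)C(C)(C)C)c(C)c1 | intermediate
7 | 4-[4-(tert-butyldimethylsilyloxy)-3-methylphenyl]-4-hydroxy-3-isopropoxycyclobut-2-en-1-one (racemic) | CC(C)OC1=CC(=O)C1(O)c1ccc(O[Si](C)(C)C(C)(C)C)c(C)c1 | intermediate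
8 | vinylketene (aryl cis to the ketene) | O=C=C/C(OC(C)C)=C(/O)c1ccc(O[Si](C)(C)C(C)(C)C)c(C)c1 | intermediate
9 | 6-(tert-butyldimethylsilyloxy)-2-isopropoxy-7-methylnaphthalene-1,4-diol | CC(C)Oc1cc(O)c2cc(O[Si](C)(C)C(C)(C)C)c(C)cc2c1O | intermediate
10 | 6-(tert-butyldimethylsilyloxy)-2-isopropoxy-7-methyl-1,4-naphthoquinone | CC(C)OC1=CC(=O)c2cc(O[Si](C)(C)C(C)(C)C)c(C)cc2C1=O | intermediate
11 | 2-amino-6-(tert-butyldimethylsilyloxy)-7-methyl-1,4-naphthoquinone | NC1=CC(=O)c2cc(O[Si](C)(C)C(C)(C)C)c(C)cc2C1=O | intermediate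
12 | methylboronic acid | CB(O)O | starting material
13 | (1R,2R)-1,2-dicyclohexylethane-1,2-diol | O[C@H](C1CCCCC1)[C@H](O)C1CCCCC1 | starting material
14 | (4R,5R)-4,5-dicyclohexyl-2-methyl-1,3,2-dioxaborolane | CB1O[C@H](C2CCCCC2)[C@@H](C2CCCCC2)O1 | intermediate
15 | (S)-1-chloroethylboronate (Cl on C12) | C[C@@H](Cl)B1O[C@H](C2CCCCC2)[C@@H](C2CCCCC2)O1 | intermediate
16 | C12–C14 boronate, (R)-but-3-en-2-yl | C=C[C@@H](C)B1O[C@H](C2CCCCC2)[C@@H](C2CCCCC2)O1 | intermediate
17 | α-chloroboronate, Cl on C11 | C=C[C@@H](C)[C@@H](Cl)B1O[C@H](C2CCCCC2)[C@@H](C2CCCCC2)O1 | intermediate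
18 | C11–C14 boronate | C=C[C@@H](C)[C@H](OCc1ccc(OC)cc1)B1O[C@H](C2CCCCC2)[C@@H](C2CCCCC2)O1 | intermediate
19 | α-chloroboronate, Cl on C10 | C=C[C@@H](C)[C@H](OCc1ccc(OC)cc1)[C@@H](Cl)B1O[C@H](C2CCCCC2)[C@@H](C2CCCCC2)O1 | intermediate
20 | C10–C14 boronate | C=C[C@@H](C)[C@H](OCc1ccc(OC)cc1)[C@H](C)B1O[C@H](C2CCCCC2)[C@@H](C2CCCCC2)O1 | intermediate
21 | α-chloroboronate, Cl on C9 | C=C[C@@H](C)[C@H](OCc1ccc(OC)cc1)[C@H](C)[C@@H](Cl)B1O[C@H](C2CCCCC2)[C@@H](C2CCCCC2)O1 | intermediate
22 | C9–C14 boronate | C=C[C@@H](C)[C@H](OCc1ccc(OC)cc1)[C@H](C)[C@H](OCc1ccc(OC)cc1)B1O[C@H](C2CCCCC2)[C@@H](C2CCCCC2)O1 | intermediate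
23 | α-chloroboronate, Cl on C8 | C=C[C@@H](C)[C@H](OCc1ccc(OC)cc1)[C@H](C)[C@H](OCc1ccc(OC)cc1)[C@@H](Cl)B1O[C@H](C2CCCCC2)[C@@H](C2CCCCC2)O1 | intermediate
24 | C8–C14 boronate | C=C[C@@H](C)[C@H](OCc1ccc(OC)cc1)[C@H](C)[C@H](OCc1ccc(OC)cc1)[C@H](C)B1O[C@H](C2CCCCC2)[C@@H](C2CCCCC2)O1 | intermediate
25 | α-chloroboronate, Cl on C7 | C=C[C@@H](C)[C@H](OCc1ccc(OC)cc1)[C@H](C)[C@H](OCc1ccc(OC)cc1)[C@H](C)[C@@H](Cl)B1O[C@H](C2CCCCC2)[C@@H](C2CCCCC2)O1 | intermediate
26 | C7–C14 boronate | C=C[C@@H](C)[C@H](OCc1ccc(OC)cc1)[C@H](C)[C@H](OCc1ccc(OC)cc1)[C@H](C)[C@H](OCc1ccc(OC)cc1)B1O[C@H](C2CCCCC2)[C@@H](C2CCCCC2)O1 | intermediate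
27 | α-chloroboronate, Cl on C6 | C=C[C@@H](C)[C@H](OCc1ccc(OC)cc1)[C@H](C)[C@H](OCc1ccc(OC)cc1)[C@H](C)[C@H](OCc1ccc(OC)cc1)[C@@H](Cl)B1O[C@H](C2CCCCC2)[C@@H](C2CCCCC2)O1 | intermediate
28 | C6–C14 boronate | C=C[C@@H](C)[C@H](OCc1ccc(OC)cc1)[C@H](C)[C@H](OCc1ccc(OC)cc1)[C@H](C)[C@H](OCc1ccc(OC)cc1)[C@H](C)B1O[C@H](C2CCCCC2)[C@@H](C2CCCCC2)O1 | intermediate
29 | α-chloroboronate, Cl on C5 | C=C[C@@H](C)[C@H](OCc1ccc(OC)cc1)[C@H](C)[C@H](OCc1ccc(OC)cc1)[C@H](C)[C@H](OCc1ccc(OC)cc1)[C@H](C)[C@@H](Cl)B1O[C@H](C2CCCCC2)[C@@H](C2CCCCC2)O1 | intermediate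
30 | C5–C14 boronate | C=C[C@@H](C)[C@H](OCc1ccc(OC)cc1)[C@H](C)[C@H](OCc1ccc(OC)cc1)[C@H](C)[C@H](OCc1ccc(OC)cc1)[C@H](C)[C@H](OCc1ccc(OC)cc1)B1O[C@H](C2CCCCC2)[C@@H](C2CCCCC2)O1 | intermediate
31 | α-chloroboronate, Cl on C4 | C=C[C@@H](C)[C@H](OCc1ccc(OC)cc1)[C@H](C)[C@H](OCc1ccc(OC)cc1)[C@H](C)[C@H](OCc1ccc(OC)cc1)[C@H](C)[C@H](OCc1ccc(OC)cc1)[C@@H](Cl)B1O[C@H](C2CCCCC2)[C@@H](C2CCCCC2)O1 | intermediate
32 | C3–C14 allylboronate | C=C[C@@H](C)[C@H](OCc1ccc(OC)cc1)[C@H](C)[C@H](OCc1ccc(OC)cc1)[C@H](C)[C@H](OCc1ccc(OC)cc1)[C@H](C)[C@H](OCc1ccc(OC)cc1)[C@H](C=C)B1O[C@H](C2CCCCC2)[C@@H](C2CCCCC2)O1 | intermediate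
33 | homologated boronate, B on C18 | C=C[C@@H](C)[C@H](OCc1ccc(OC)cc1)[C@H](C)[C@H](OCc1ccc(OC)cc1)[C@H](C)[C@H](OCc1ccc(OC)cc1)[C@H](C)[C@H](OCc1ccc(OC)cc1)[C@H](C=C)CB1O[C@H](C2CCCCC2)[C@@H](C2CCCCC2)O1 | intermediate
34 | dienol | C=C[C@@H](C)[C@H](OCc1ccc(OC)cc1)[C@H](C)[C@H](OCc1ccc(OC)cc1)[C@H](C)[C@H](OCc1ccc(OC)cc1)[C@H](C)[C@H](OCc1ccc(OC)cc1)[C@H](C=C)CO | intermediate
35 | methacrylate of 34 | C=C[C@@H](C)[C@H](OCc1ccc(OC)cc1)[C@H](C)[C@H](OCc1ccc(OC)cc1)[C@H](C)[C@H](OCc1ccc(OC)cc1)[C@H](C)[C@H](OCc1ccc(OC)cc1)[C@H](C=C)COC(=O)C(C)=C | intermediate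
36 | vinyl lactone | C=C[C@@H](C)[C@H](OCc1ccc(OC)cc1)[C@H](C)[C@H](OCc1ccc(OC)cc1)[C@H](C)[C@H](OCc1ccc(OC)cc1)[C@H](C)[C@H](OCc1ccc(OC)cc1)[C@H]1COC(=O)C(C)=C1 | intermediate
37 | lactone enal | O=C/C=C/[C@@H](C)[C@H](OCc1ccc(OC)cc1)[C@H](C)[C@H](OCc1ccc(OC)cc1)[C@H](C)[C@H](OCc1ccc(OC)cc1)[C@H](C)[C@H](OCc1ccc(OC)cc1)[C@H]1COC(=O)C(C)=C1 | intermediate
38 | ethyl dienoate lactone | CCOC(=O)/C(C)=C\C=C\[C@@H](C)[C@H](OCc1ccc(OC)cc1)[C@H](C)[C@H](OCc1ccc(OC)cc1)[C@H](C)[C@H](OCc1ccc(OC)cc1)[C@H](C)[C@H](OCc1ccc(OC)cc1)[C@H]1COC(=O)C(C)=C1 | intermediate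
39 | hydroxy diacid | OC(=O)/C(C)=C\C=C\[C@@H](C)[C@H](OCc1ccc(OC)cc1)[C@H](C)[C@H](OCc1ccc(OC)cc1)[C@H](C)[C@H](OCc1ccc(OC)cc1)[C@H](C)[C@H](OCc1ccc(OC)cc1)[C@@H](CO)/C=C(/C)C(=O)O | intermediate
40 | lactone C17 carboxylic acid | OC(=O)/C(C)=C\C=C\[C@@H](C)[C@H](OCc1ccc(OC)cc1)[C@H](C)[C@H](OCc1ccc(OC)cc1)[C@H](C)[C@H](OCc1ccc(OC)cc1)[C@H](C)[C@H](OCc1ccc(OC)cc1)[C@H]1COC(=O)C(C)=C1 | intermediate
41 | acid chloride of 40 | ClC(=O)/C(C)=C\C=C\[C@@H](C)[C@H](OCc1ccc(OC)cc1)[C@H](C)[C@H](OCc1ccc(OC)cc1)[C@H](C)[C@H](OCc1ccc(OC)cc1)[C@H](C)[C@H](OCc1ccc(OC)cc1)[C@H]1COC(=O)C(C)=C1 | intermediate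
42 | sodium salt of 11 | [Na+].[NH-]C1=CC(=O)c2cc(O[Si](C)(C)C(C)(C)C)c(C)cc2C1=O | intermediate
43 | protected amide | O=C(NC1=CC(=O)c2cc(O[Si](C)(C)C(C)(C)C)c(C)cc2C1=O)/C(C)=C\C=C\[C@@H](C)[C@H](OCc1ccc(OC)cc1)[C@H](C)[C@H](OCc1ccc(OC)cc1)[C@H](C)[C@H](OCc1ccc(OC)cc1)[C@H](C)[C@H](OCc1ccc(OC)cc1)[C@H]1COC(=O)C(C)=C1 | intermediate
44 | tetraol lactone | O=C(NC1=CC(=O)c2cc(O[Si](C)(C)C(C)(C)C)c(C)cc2C1=O)/C(C)=C\C=C\[C@@H](C)[C@H](O)[C@H](C)[C@H](O)[C@H](C)[C@H](O)[C@H](C)[C@H](O)[C@H]1COC(=O)C(C)=C1 | intermediate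
45 | CNP0594257.1 | C/C(=C/[C@H](CO)[C@@H](O)[C@@H](C)[C@@H](O)[C@@H](C)[C@@H](O)[C@@H](C)[C@@H](O)[C@H](C)/C=C/C=C(/C)C(=O)NC1=CC(=O)c2cc(O)c(C)cc2C1=O)C(=O)O | target

Total step count: 23. Longest linear sequence: 18 steps (steps 6 to 23).

Steps most likely to fail

**Step 21.**
- The nitrogen of 11 is a vinylogous amide, so acylation may be slow. A slow reaction gives time for Z-to-E isomerisation of the acyl chloride and for acylation at oxygen or at C3′.
- The fallback sets out from 11 and 40 and comes back at 43.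
- 11 is reduced with Na2S2O4 (THF/H2O) to 2-amino-6-(tert-butyldimethylsilyloxy)-7-methylnaphthalene-1,4-diol F1, whose nitrogen is an ordinary electron-rich arylamine.
- F1 is coupled under argon with 40 (EDC, HOAt, CH2Cl2) to the N-acyl aminohydroquinone F2.
- Ag2O then re-oxidises F2 to 43.

**Step 18.**
- Closure onto the electron-poor 1,1-disubstituted alkene next to the branched C4 may be slow. Dimerisation at the C13 vinyl group, or capping of the C3 vinyl group, would then compete.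
- The fallback sets out from 30 (through 31) and comes back at 36, which then needs only the cross-metathesis half of step 18. It takes the Z alkene from a vinyl iodide instead of from a ring closure.
- Propargyl alcohol is methylmagnesiated (MeMgBr, CuI) and iodinated to (Z)-3-iodo-2-methylprop-2-en-1-ol F3.
- F3 is silylated to its TBS ether F4, and t-BuLi converts F4 to the alkenyllithium F5.
- F5 takes the place of the vinyl Grignard reagent on 31 and gives the C4-alkenyl boronate F6.
- LiCH2Cl gives the homologated boronate F7, and NaOH/H2O2 gives the C18 alcohol F8.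
- Bu4NF gives the (Z)-ene-1,5-diol F9.
- MnO2 oxidises the allylic alcohol of F9 through the lactol to 36.

**Step 15.**
- In the ninth iteration, four Lewis-basic ethers may tie up ZnCl2 and slow the 1,2-shifts.
- Slow shifts leave time for chloride exchange at C4 and for a 1,3-shift of boron in the allylboronate.
- The fallback sets out from 28 (through 29) and comes back at 34. It replaces the last two homologations by a substrate-controlled allylboration.
- 29 is oxidised (H2O2, NaHCO3 buffer) to the C5 aldehyde F10.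
- The (Z)-4-(tert-butyldimethylsilyloxy)but-2-enylboronic acid pinacol ester F11 is made from (Z)-tert-butyl[(3-iodoallyl)oxy]dimethylsilane by iodine–lithium exchange and trapping with 2-(chloromethyl)-4,4,5,5-tetramethyl-1,3,2-dioxaborolane.
- F11 adds to F10 through a chair transition state. Z-allylboronates prefer the anti-Felkin mode with α-methyl aldehydes, so this should give the 4,5-syn-5,6-anti homoallylic alcohol F12.
- PMB trichloroacetimidate with Sc(OTf)3 (cat.) gives the PMB ether F13.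
- Bu4NF frees the C18 hydroxyl to give 34.

Further compounds
F1 | step 21 | 2-amino-6-(tert-butyldimethylsilyloxy)-7-methylnaphthalene-1,4-diol | Nc1cc(O)c2cc(O[Si](C)(C)C(C)(C)C)c(C)cc2c1O
F2 | step 21 | N-acyl aminohydroquinone | O=C(Nc1cc(O)c2cc(O[Si](C)(C)C(C)(C)C)c(C)cc2c1O)/C(C)=C\C=C\[C@@H](C)[C@H](OCc1ccc(OC)cc1)[C@H](C)[C@H](OCc1ccc(OC)cc1)[C@H](C)[C@H](OCc1ccc(OC)cc1)[C@H](C)[C@H](OCc1ccc(OC)cc1)[C@H]1COC(=O)C(C)=C1
F3 | step 18 | (Z)-3-iodo-2-methylprop-2-en-1-ol | OC/C(C)=C\I
F4 | step 18 | (Z)-tert-butyl[(3-iodo-2-methylallyl)oxy]dimethylsilane | CC(C)(C)[Si](C)(C)OC/C(C)=C\I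
F5 | step 18 | (Z)-3-(tert-butyldimethylsilyloxy)-2-methylprop-1-enyllithium | CC(C)(C)[Si](C)(C)OC/C(C)=C\[Li]
F6 | step 18 | C4-alkenyl boronate | C=C[C@@H](C)[C@H](OCc1ccc(OC)cc1)[C@H](C)[C@H](OCc1ccc(OC)cc1)[C@H](C)[C@H](OCc1ccc(OC)cc1)[C@H](C)[C@H](OCc1ccc(OC)cc1)[C@H](/C=C(/C)CO[Si](C)(C)C(C)(C)C)B1O[C@H](C2CCCCC2)[C@@H](C2CCCCC2)O1
F7 | step 18 | homologated boronate, B on C18 | C=C[C@@H](C)[C@H](OCc1ccc(OC)cc1)[C@H](C)[C@H](OCc1ccc(OC)cc1)[C@H](C)[C@H](OCc1ccc(OC)cc1)[C@H](C)[C@H](OCc1ccc(OC)cc1)[C@H](/C=C(/C)CO[Si](C)(C)C(C)(C)C)CB1O[C@H](C2CCCCC2)[C@@H](C2CCCCC2)O1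
F8 | step 18 | C18 alcohol with C1 silyl ether | C=C[C@@H](C)[C@H](OCc1ccc(OC)cc1)[C@H](C)[C@H](OCc1ccc(OC)cc1)[C@H](C)[C@H](OCc1ccc(OC)cc1)[C@H](C)[C@H](OCc1ccc(OC)cc1)[C@H](/C=C(/C)CO[Si](C)(C)C(C)(C)C)CO
F9 | step 18 | (Z)-ene-1,5-diol | C=C[C@@H](C)[C@H](OCc1ccc(OC)cc1)[C@H](C)[C@H](OCc1ccc(OC)cc1)[C@H](C)[C@H](OCc1ccc(OC)cc1)[C@H](C)[C@H](OCc1ccc(OC)cc1)[C@H](/C=C(/C)CO)CO
F10 | step 15 | C5 aldehyde | C=C[C@@H](C)[C@H](OCc1ccc(OC)cc1)[C@H](C)[C@H](OCc1ccc(OC)cc1)[C@H](C)[C@H](OCc1ccc(OC)cc1)[C@H](C)C=O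
F11 | step 15 | (Z)-4-(tert-butyldimethylsilyloxy)but-2-enylboronic acid pinacol ester | CC(C)(C)[Si](C)(C)OC/C=C\CB1OC(C)(C)C(C)(C)O1
F12 | step 15 | homoallylic alcohol (free C5 hydroxyl, C18 silyl ether) | C=C[C@@H](C)[C@H](OCc1ccc(OC)cc1)[C@H](C)[C@H](OCc1ccc(OC)cc1)[C@H](C)[C@H](OCc1ccc(OC)cc1)[C@H](C)[C@H](O)[C@H](C=C)CO[Si](C)(C)C(C)(C)C
F13 | step 15 | C5 PMB ether of F12 | C=C[C@@H](C)[C@H](OCc1ccc(OC)cc1)[C@H](C)[C@H](OCc1ccc(OC)cc1)[C@H](C)[C@H](OCc1ccc(OC)cc1)[C@H](C)[C@H](OCc1ccc(OC)cc1)[C@H](C=C)CO[Si](C)(C)C(C)(C)C
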